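**Retrosynthetic overview**
- The quaternary lactone carbon C3 carries an O atom and the benzylic CH2 of ring A on the same carbon. This O–C3–CH2Ar unit is read as an aryl oxirane whose benzylic C–O bond has been hydrogenolysed.
- The spiro-oxirane is disconnected into a carbene at lactone C3 (from an α-diazo-γ-butyrolactone) and the C=O group of O-silylated vanillin. One step would then form the benzylic C–C3 bond, the C3–O bond and the quaternary stereocentre.
- Enabling feature: C3 of the five-membered lactone bears geminal O and benzylic C. Ring A is electron-rich (para O-substituent), and the CH(O)Ar arm on C4 (ring B) screens one face of the lactone.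
- The diazo lactone derives from a 4-(α-hydroxybenzyl)butyrolactone. That lactone is made by a proline cross-aldol of the same silylated vanillin with methyl 4-oxobutanoate, which sets C4 and the carbinol carbon.
- Ring order: γ-lactone (step 2), then the temporary oxirane (formed in step 5, opened in step 6). Both arenes come from vanillin.

Key step: step 5

Remark: the configuration of the benzylic oxirane carbon formed in step 5 is left open (either epimer or a mixture), because step 6 turns this carbon into CH2.

Step 1
Reactants: 1 vanillin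
Product: 2 4-[(tert-butyldimethylsilyl)oxy]-3-methoxybenzaldehyde
Conditions: TBSCl, imidazole, DMF, 0 °C to rt
Reagents that add atoms: tert-butyldimethylsilyl chloride, C[Si](C)(Cl)C(C)(C)C
Why: Standard O-silylation of a phenol (substitution at silicon with imidazole as base and catalyst) gives a fluoride-labile ether that tolerates amide bases, hydride and hydrogenation, and no stereocentre is created.

Step 2
Reactants: 2 4-[(tert-butyldimethylsilyl)oxy]-3-methoxybenzaldehyde; 3 methyl 4-oxobutanoate
Product: 6 (4R)-4-[(R)-{4-[(tert-butyldimethylsilyl)oxy]-3-methoxyphenyl}(hydroxy)methyl]oxolan-2-one, via anti-aldol aldehyde 4 (not isolated), via diol ester 5 (not isolated)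
Conditions: L-proline (20 mol %), DMF, 4 °C, slow addition of 3; then MeOH, NaBH4, −20 °C; aq. NH4Cl work-up
Reagents that add atoms: none
Why: In this proline-catalysed direct cross-aldol reaction (enamine catalysis), followed by borohydride reduction and 5-exo-trig lactonisation and closely precedented for aromatic aldehydes, the E-enamine of 3 with (S)-proline should attack the Re face of 2 in the acid-bridged chair-like transition state, which sets the carbinol carbon as R and the neighbouring carbon in the anti sense, after which the primary alcohol of 5 closes the γ-lactone faster than the hindered benzylic one.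

Step 3
Reactants: 6 (4R)-4-[(R)-{4-[(tert-butyldimethylsilyl)oxy]-3-methoxyphenyl}(hydroxy)methyl]oxolan-2-one
Product: 7 (4R)-4-[(R)-[(tert-butyldimethylsilyl)oxy]{4-[(tert-butyldimethylsilyl)oxy]-3-methoxyphenyl}methyl]oxolan-2-one
Conditions: TBSOTf, 2,6-lutidine, CH2Cl2, 0 °C
Reagents that add atoms: tert-butyldimethylsilyl triflate, C[Si](C)(OS(=O)(=O)C(F)(F)F)C(C)(C)C
Why: O-silylation with a silyl triflate and a hindered pyridine base masks the only O–H bond, which would otherwise consume base in step 4 and insert into the carbene in step 5, and it leaves both stereocentres untouched.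

Step 4
Reactants: 7 (4R)-4-[(R)-[(tert-butyldimethylsilyl)oxy]{4-[(tert-butyldimethylsilyl)oxy]-3-methoxyphenyl}methyl]oxolan-2-one
Product: 9 (4R)-3-diazo-4-[(R)-[(tert-butyldimethylsilyl)oxy]{4-[(tert-butyldimethylsilyl)oxy]-3-methoxyphenyl}methyl]oxolan-2-one, via trifluoroacetyl lactone 8 (not isolated)
Conditions: LiN(SiMe3)2, THF, −78 °C, then CF3CO2CH2CF3; 1 M HCl work-up; crude 8, MsN3, Et3N, H2O (1 equiv), MeCN, rt
Reagents that add atoms: methanesulfonyl azide, CS(=O)(=O)N=[N+]=[N-]; 2,2,2-trifluoroethyl trifluoroacetate, O=C(OCC(F)(F)F)C(F)(F)F (its CF3CO group stays only in 8)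
Why: In this detrifluoroacetylative Regitz diazo transfer the only enolisable position (lactone C3) is activated as the trifluoroacetyl derivative 8, whose enolate takes up N2 from the sulfonyl azide and passes the trifluoroacetyl group to the sulfonamide nitrogen, while C4 and the carbinol carbon are not involved.

Step 5
Reactants: 9 (4R)-3-diazo-4-[(R)-[(tert-butyldimethylsilyl)oxy]{4-[(tert-butyldimethylsilyl)oxy]-3-methoxyphenyl}methyl]oxolan-2-one; 2 4-[(tert-butyldimethylsilyl)oxy]-3-methoxybenzaldehyde
Product: 12 (3R,7R)-2-{4-[(tert-butyldimethylsilyl)oxy]-3-methoxyphenyl}-7-[(R)-[(tert-butyldimethylsilyl)oxy]{4-[(tert-butyldimethylsilyl)oxy]-3-methoxyphenyl}methyl]-1,5-dioxaspiro[2.4]heptan-4-one (C2 open), via rhodium carbene 10 (not isolated), via carbonyl ylide 11 (not isolated)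
Conditions: Rh2(OPiv)4 (1 mol %), 2 (1.2 equiv), 4 Å molecular sieves, CH2Cl2, −78 to −20 °C, slow addition of 9
Reagents that add atoms: none
Why: Proposed new method: dirhodium tetrapivalate removes N2 from 9, the electrophilic carbene carbon of 10 (lactone C3) is attacked by the carbonyl O of the electron-rich aldehyde 2 to give carbonyl ylide 11, and the lactone-enolate carbon of 11 then bonds to the former aldehyde carbon, so the benzylic C–C3 bond and the C3–O bond form in one operation. The closest known reaction types are the dirhodium-catalysed epoxidation of aromatic aldehydes with diazo esters and cyclic diazo amides via carbonyl ylides, and the intermolecular reactions of five-membered cyclic α-diazo carbonyl compounds that carry a tertiary β-C–H; new is their combination on a β-branched α-diazo-γ-butyrolactone. The only ring closed is the oxirane, by conrotatory four-electron electrocyclisation of the carbonyl ylide. In planar 11 the ylide O lies in the lactone plane and the CH(OTBS)Ar arm on C4 turns pseudo-axial to avoid it, so the ArCH terminus should bond to C3 on the face anti to that arm and O ends syn to it, which is the target configuration at C3, whereas the benzylic oxirane carbon is not controlled and stops being a stereocentre in step 6. The step needs ylide formation to outrun the 1,2-shift of the C4–H (secured by the five-membered ring that keeps the carbene conjugated with the C=O, the bulky pivalate ligands, the low temperature and the nucleophilic aldehyde O), and it needs ring closure to outrun cycloaddition of 11 to a second aldehyde (secured by the donor-substituted ring A, which stabilises the oxocarbenium end and makes 2 a poor dipolarophile, and by the small excess of 2).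

Step 6
Reactants: 12 spiro-oxirane (1,5-dioxaspiro[2.4]heptan-4-one described in step 5)
Product: 13 (3S,4R)-3-hydroxy-3-({4-[(tert-butyldimethylsilyl)oxy]-3-methoxyphenyl}methyl)-4-[(R)-[(tert-butyldimethylsilyl)oxy]{4-[(tert-butyldimethylsilyl)oxy]-3-methoxyphenyl}methyl]oxolan-2-one
Conditions: H2 (1 atm), 10% Pd/C, EtOAc, rt
Reagents that add atoms: none
Why: Regioselective catalytic hydrogenolysis of the benzylic C–O bond of an aryl glycidic ester, a well-known route to α-hydroxy esters, should open the strained oxirane only at the ArCH–O bond, so the C3–O bond keeps its configuration and the far less reactive benzylic silyl ether next to ring B survives the neutral conditions.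

Step 7
Reactants: 13 tris-silyl ether described in step 6
Product: 14 (3S,4R)-3-hydroxy-4-[(R)-hydroxy(4-hydroxy-3-methoxyphenyl)methyl]-3-[(4-hydroxy-3-methoxyphenyl)methyl]oxolan-2-one (target)
Conditions: TBAF, AcOH (1:1, 4 equiv each), THF, 0 °C to rt
Reagents that add atoms: none
Why: Fluoride-induced cleavage of the two aryl silyl ethers and the benzylic silyl ether, buffered with acetic acid so that no phenoxide can expel the benzylic oxygen as a quinone methide or start translactonisation, should free the target without touching a stereocentre.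

**Compound list**
1 | vanillin (4-hydroxy-3-methoxybenzaldehyde) | COc1cc(C=O)ccc1O | starting material
2 | 4-[(tert-butyldimethylsilyl)oxy]-3-methoxybenzaldehyde | COc1cc(C=O)ccc1O[Si](C)(C)C(C)(C)C | intermediate
3 | methyl 4-oxobutanoate | COC(=O)CCC=O | starting material
4 | methyl (3S,4R)-4-{4-[(tert-butyldimethylsilyl)oxy]-3-methoxyphenyl}-3-formyl-4-hydroxybutanoate | COC(=O)C[C@H](C=O)[C@@H](O)c1ccc(O[Si](C)(C)C(C)(C)C)c(OC)c1 | intermediate
5 | methyl (3R,4R)-4-{4-[(tert-butyldimethylsilyl)oxy]-3-methoxyphenyl}-4-hydroxy-3-(hydroxymethyl)butanoate | COC(=O)C[C@H](CO)[C@@H](O)c1ccc(O[Si](C)(C)C(C)(C)C)c(OC)c1 | intermediate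
6 | (4R)-4-[(R)-{4-[(tert-butyldimethylsilyl)oxy]-3-methoxyphenyl}(hydroxy)methyl]oxolan-2-one | O=C1OC[C@H]([C@@H](O)c2ccc(O[Si](C)(C)C(C)(C)C)c(OC)c2)C1 | intermediate
7 | (4R)-4-[(R)-[(tert-butyldimethylsilyl)oxy]{4-[(tert-butyldimethylsilyl)oxy]-3-methoxyphenyl}methyl]oxolan-2-one | O=C1OC[C@H]([C@@H](O[Si](C)(C)C(C)(C)C)c2ccc(O[Si](C)(C)C(C)(C)C)c(OC)c2)C1 | intermediate
8 | 3-(trifluoroacetyl) derivative of 7 (C3 open, C4 and carbinol carbon as in 7) | O=C1OC[C@H]([C@@H](O[Si](C)(C)C(C)(C)C)c2ccc(O[Si](C)(C)C(C)(C)C)c(OC)c2)C1C(=O)C(F)(F)F | intermediate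
9 | (4R)-3-diazo-4-[(R)-[(tert-butyldimethylsilyl)oxy]{4-[(tert-butyldimethylsilyl)oxy]-3-methoxyphenyl}methyl]oxolan-2-one | O=C1OC[C@H]([C@@H](O[Si](C)(C)C(C)(C)C)c2ccc(O[Si](C)(C)C(C)(C)C)c(OC)c2)C1=[N+]=[N-] | intermediate
10 | rhodium carbene at lactone C3 (drawn as the free carbene, metal omitted; other centres as in 9) | O=C1OC[C@H]([C@@H](O[Si](C)(C)C(C)(C)C)c2ccc(O[Si](C)(C)C(C)(C)C)c(OC)c2)[C]1 | intermediate
11 | carbonyl ylide from 10 and 2 (C3 carbanion/enolate, O-arylmethylidene oxonium) | O=C1OC[C@H]([C@@H](O[Si](C)(C)C(C)(C)C)c2ccc(O[Si](C)(C)C(C)(C)C)c(OC)c2)[C-]1[O+]=Cc1ccc(O[Si](C)(C)C(C)(C)C)c(OC)c1 | intermediate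
12 | (3R,7R)-2-aryl-7-[(R)-aryl(silyloxy)methyl]-1,5-dioxaspiro[2.4]heptan-4-one (aryl = 4-TBSO-3-methoxyphenyl; oxirane O syn to the C7 arm; C2 open) | COc1cc(C3O[C@@]32C(=O)OC[C@@H]2[C@@H](O[Si](C)(C)C(C)(C)C)c2ccc(O[Si](C)(C)C(C)(C)C)c(OC)c2)ccc1O[Si](C)(C)C(C)(C)C | intermediate
13 | (3S,4R)-3-hydroxy-3-(4-TBSO-3-methoxybenzyl)-4-[(R)-(TBSO)(4-TBSO-3-methoxyphenyl)methyl]oxolan-2-one | COc1cc(C[C@@]2(O)C(=O)OC[C@@H]2[C@@H](O[Si](C)(C)C(C)(C)C)c2ccc(O[Si](C)(C)C(C)(C)C)c(OC)c2)ccc1O[Si](C)(C)C(C)(C)C | intermediate
14 | (3S,4R)-3-hydroxy-4-[(R)-hydroxy(4-hydroxy-3-methoxyphenyl)methyl]-3-[(4-hydroxy-3-methoxyphenyl)methyl]oxolan-2-one | COc1cc(C[C@@]2(O)C(=O)OC[C@@H]2[C@@H](O)c2ccc(O)c(OC)c2)ccc1O | target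

**Step count**
- Total step count: 7.
- Longest linear sequence: 7 steps (1 → 2 → 6 → 7 → 9 → 12 → 13 → 14). Compound 2 enters the route twice.

**Steps most likely to fail**

1. **Step 5 (Proposed new method).**
   - What may go wrong: migration of the C4–H to the carbene carbon, capture of the ylide by a second aldehyde molecule or by the lactone carbonyl oxygen, or too little facial bias in the ring closure.
   - Fallback: known chemistry with reversed polarity (nucleophilic C3, electrophilic benzylic carbon). It sets out from 7 and comes back at 14.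
   - Compound 7 is deprotonated with KN(SiMe3)2 in THF at −78 °C and oxidised with 3-phenyl-2-(phenylsulfonyl)oxaziridine to the α-hydroxy lactone F1. Its C3 epimers are of no consequence.
   - F1 is silylated with Et3SiOTf and 2,6-lutidine to the triethylsilyl ether F2.
   - In parallel, 2 is reduced with NaBH4 to the benzylic alcohol F3, which an Appel reaction (CBr4, PPh3) converts into the benzylic bromide F4.
   - F2 is deprotonated with LiN(iPr)2 in THF/DMPU at −78 °C and the planar enolate is alkylated with F4. Attack anti to the C4 arm, as is usual for β-substituted butyrolactone enolates, should give the fully silylated lignan F5.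
   - The conditions of step 7 turn F5 into 14.

2. **Step 2.**
   - What may go wrong: slow addition of the enamine to the electron-rich aldehyde, so that self-aldolisation of the donor takes over, and partial loss of the aryl silyl ether during the borohydride stage.
   - Fallback: sets out from 2 and comes back at 6.
   - Compound 2 is homologated with ethyl diazoacetate and SnCl2 (Roskamp reaction) to the β-keto ester F6.
   - Noyori asymmetric transfer hydrogenation with RuCl(p-cymene)[(R,R)-TsDPEN] in HCO2H/Et3N should give the (R)-β-hydroxy ester F7.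
   - The dianion of F7 (LiN(iPr)2, 2.2 equiv, THF, −78 to −20 °C) is alkylated with tert-butyl bromoacetate in the anti sense (Fráter–Seebach alkylation) to the succinate F8.
   - LiBH4 reduces only the ethyl ester, and the resulting diol tert-butyl ester F9 lactonises to 6 on warming with a catalytic amount of pyridinium tosylate in toluene.

3. **Step 6.**
   - What may go wrong: over-reduction by hydrogenolysis of the second benzylic C–O bond next to ring B, or acid-induced rearrangement of the electron-rich oxirane on the catalyst support.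
   - Fallback: sets out from 12 and comes back at 13.
   - The oxirane is opened at the benzylic carbon with MgBr2·OEt2 in Et2O at −20 °C to the bromohydrin F10.
   - The C–Br bond is then removed in a radical chain reduction with Bu3SnH and AIBN in toluene at 80 °C. This does not touch benzylic C–O bonds.

**Further compounds**
F1 | step 5 | 3-hydroxy derivative of 7 (C3 open, other centres as in 7) | O=C1OC[C@H]([C@@H](O[Si](C)(C)C(C)(C)C)c2ccc(O[Si](C)(C)C(C)(C)C)c(OC)c2)C1O
F2 | step 5 | 3-(triethylsilyloxy) derivative of 7 (C3 open, other centres as in 7) | O=C1OC[C@H]([C@@H](O[Si](C)(C)C(C)(C)C)c2ccc(O[Si](C)(C)C(C)(C)C)c(OC)c2)C1O[Si](CC)(CC)CC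
F3 | step 5 | {4-[(tert-butyldimethylsilyl)oxy]-3-methoxyphenyl}methanol | COc1cc(CO)ccc1O[Si](C)(C)C(C)(C)C
F4 | step 5 | 4-(bromomethyl)-1-[(tert-butyldimethylsilyl)oxy]-2-methoxybenzene | COc1cc(CBr)ccc1O[Si](C)(C)C(C)(C)C
F5 | step 5 | O3-triethylsilyl ether of 13 (all centres as in 13) | COc1cc(C[C@@]2(O[Si](CC)(CC)CC)C(=O)OC[C@@H]2[C@@H](O[Si](C)(C)C(C)(C)C)c2ccc(O[Si](C)(C)C(C)(C)C)c(OC)c2)ccc1O[Si](C)(C)C(C)(C)C
F6 | step 2 | ethyl 3-{4-[(tert-butyldimethylsilyl)oxy]-3-methoxyphenyl}-3-oxopropanoate | CCOC(=O)CC(=O)c1ccc(O[Si](C)(C)C(C)(C)C)c(OC)c1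
F7 | step 2 | ethyl (3R)-3-{4-[(tert-butyldimethylsilyl)oxy]-3-methoxyphenyl}-3-hydroxypropanoate | CCOC(=O)C[C@@H](O)c1ccc(O[Si](C)(C)C(C)(C)C)c(OC)c1
F8 | step 2 | 4-tert-butyl 1-ethyl (2S)-2-[(R)-{4-[(tert-butyldimethylsilyl)oxy]-3-methoxyphenyl}(hydroxy)methyl]butanedioate | CCOC(=O)[C@@H](CC(=O)OC(C)(C)C)[C@@H](O)c1ccc(O[Si](C)(C)C(C)(C)C)c(OC)c1
F9 | step 2 | tert-butyl (3R,4R)-4-{4-[(tert-butyldimethylsilyl)oxy]-3-methoxyphenyl}-4-hydroxy-3-(hydroxymethyl)butanoate | CC(C)(C)OC(=O)C[C@H](CO)[C@@H](O)c1ccc(O[Si](C)(C)C(C)(C)C)c(OC)c1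
F10 | step 6 | bromohydrin of 12: 13 with Br on the ring A benzylic carbon (that carbon open, other centres as in 13) | COc1cc(C(Br)[C@@]2(O)C(=O)OC[C@@H]2[C@@H](O[Si](C)(C)C(C)(C)C)c2ccc(O[Si](C)(C)C(C)(C)C)c(OC)c2)ccc1O[Si](C)(C)C(C)(C)C
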